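The runs are calculated for substances that don't exist; scatter was added.

A curve that flattens tempts me to give it more time, and that is the pitfall in this flask, where I must decide what to charge and when to stop.

all flasks: electrophile 16 mM

|  | nucleophile | free base | protic impurity | remark | time |
|---|---|---|---|---|---|
| theta | 1 equiv | 0.80 equiv | 8 mM | run made earlier |  |
| gamma | 1 equiv | 0.80 equiv | 12 mM | run made earlier |  |
| flask | 1.00 equiv | 0.800 equiv | 16.0 mM |  | 30 min |

- theta (time / min: electrophile / %, target / %): 1.33: 66.8, 33.6; 2.50: 54.1, 45.6; 5.00: 42.7, 57.5; 10.0: 32.9, 66.6; 20.0: 26.7, 73.1
- gamma (time / min: electrophile / %, target / %): 1.50: 64.7, 35.3; 5.00: 43.5, 57.5; 8.00: 37.3, 63.3; 12.0: 32.1, 67.3; 20.0: 29.4, 70.7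

(readings scatter by 0.5 percentage points)

- the earlier runs do not show how much of nucleophile is bound; that part of a forecast is a guess
- a reading or a percentage of target counts all its forms, free or not

1. part of the electrophile that has reacted at 30 min
2. share of free nucleophile in free nucleophile and protonated nucleophile together, at 30 min

Electrophile and target add up to about the charge in both runs, so I count each turnover as using one nucleophile and setting free one acid. If a remaining nucleophile or the free base, the acid scavenger, must take that acid, turnover stalls where the acid set free equals what can still take it. That point is the acid limit c\*, the mean of the equivalents of nucleophile and free base, 90.0 %, and each point of conversion short of it means two points of base lost elsewhere.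

Treating both runs as stopped, theta reads 73.1 % of target at 20.0 min, so it has lost 33.8 % of the electrophile charge in base. Gamma, with more protic impurity, reads 70.7 % and has lost 38.6 %. The same step of impurity again gives me 68.3 % at 20.0 min in this flask, and a little more later. So I charge the flask as written and stop at 30 min.

The forecast gives 70.5 % reacted and 11 % free, expecting “a near stall around 70–71% at 30 min”; my figure is for the earlier time, and the forecast adds “The free share is a guess”.

The flask gives 70.7 % reacted and a free share of 2.86 %, 8.1 percentage points below the forecast.

    electrophile + nucleophile → acid set free + target (k = 31.0 /M/min)
    nucleophile + acid set free ⇌ protonated nucleophile, settled at all times (K = 49000 /M)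
    acid set free + free base ⇌ salt of the base, settled at all times (K = 1.10 × 10⁵ /M)
    nucleophile + target ⇌ idle adduct, settled at all times (K = 130 /M)
    protic impurity + free base → quenched reagent (k = 15.0 /M/min)

The half-life of electrophile by the forward step alone is 1.4 min with the other concentrations as charged, but 170 min at 30.0 min, longer than the 30 min of the run. Counting the 6.48 mM of quenched reagent as base lost puts the acid limit of this flask at 69.8 %, and the same count for the neighbour flask charged with 0.480 equiv of free base, with 3.46 mM of quenched reagent, gives 63.2 %, where that flask reached 65.3 %.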